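**Retrosynthetic overview**
1. The seven-membered dienol lactone (C8–C(=O)–O–CH=C) is closed last from an aldehydo acid. Its carbonyl carbon comes from CO at an aryl C–Cl bond and its formyl carbon from CO at an enol triflate.
2. The bond between C7 and the quaternary carbon is cut to an aryl bromide and 2,6-dimethylcyclohexanone; an asymmetric α-arylation sets the only stereocentre (S).
3. The quinone ring is cut at both aryl–C(=O) bonds to 3-bromo-4-chlorophenyllithium and a thiazine-fused cyclobutenedione (addition, then electrocyclic ring expansion).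
4. Feature used: N4 and S1 of the dioxothiazine sit on the adjacent quinone carbons C4a and C10a. The N-side carbonyl C5 is para to C8 (lactone C=O) and the S-side carbonyl C10 is para to C7 (quaternary carbon); the N,S-cyclobutenedione stores this orientation before the quinone exists.
5. Ring order: thiazine (on the squarate) → quinone ring → cyclohexene (brought in intact) → oxepinone lactone.

Key step: step 3

Remark: the quaternary carbon is read as S from the given SMILES; ring positions follow naphtho[2,3-b][1,4]thiazine numbering (S1, N4, C5–C10), and between steps 5 and 10 the quinone is carried as its hydroquinone dimethyl ether and the ring nitrogen as N-PMB.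

**Route**

Step 1
Reactants: 1 cysteamine (2-aminoethanethiol); 2 4-methoxybenzaldehyde
Product: 4 2-[(4-methoxybenzyl)amino]ethanethiol, via 2-(4-methoxyphenyl)thiazolidine 3 (not isolated)
Conditions: EtOH, rt, Ar; then NaBH4 (excess), 60 °C; degassed aqueous work-up
Reagents that add atoms: none
Why: Reductive amination: the aldehyde and the aminothiol condense to the thiazolidine, which is in ring–chain equilibrium with the iminium thiolate and is therefore reduced by borohydride to the N-benzylated aminothiol with the thiol left free.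

Step 2
Reactants: 4 2-[(4-methoxybenzyl)amino]ethanethiol; 5 diethyl squarate
Product: 7 5-(4-methoxybenzyl)-2-thia-5-azabicyclo[4.2.0]oct-1(6)-ene-7,8-dione, via squaramide ester thiol 6 (not isolated)
Conditions: Et3N (2 equiv), EtOH (0.05 M), 0 °C → rt, then 60 °C, Ar
Reagents that add atoms: none
Why: Squarate esters undergo addition–elimination at their vinylogous ester carbons, so the secondary amine replaces one ethoxy group and the tethered thiol then replaces the other in a six-membered ring closure that forms the thiazine on the four-membered ring.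

Step 3
Reactants: 8 2-bromo-1-chloro-4-iodobenzene; 7 5-(4-methoxybenzyl)-2-thia-5-azabicyclo[4.2.0]oct-1(6)-ene-7,8-dione
Product: 12 7-bromo-8-chloro-4-(4-methoxybenzyl)-3,4-dihydro-2H-naphtho[2,3-b][1,4]thiazine-5,10-dione, via 3-bromo-4-chlorophenyllithium 9 (not isolated), via hydroxycyclobutenone adduct 10 (not isolated), via naphthohydroquinone 11 (not isolated)
Conditions: 8 (1.15 equiv), n-BuLi (1.1 equiv), THF, −78 °C, 10 min; cannulate into 7, THF, −78 °C; aq. NH4Cl at −78 °C, extract, concentrate (crude 10, not purified); p-xylene, 138 °C, Ar; then air, rt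
Reagents that add atoms: none
Why: Iodine–lithium exchange is much faster than exchange at bromine or chlorine at −78 °C, and the aryllithium adds 1,2 to C7=O of 7 (bicyclo numbering), the carbonyl that is conjugated only with sulfur (thioester-like) and lies next to the N-bearing carbon, rather than to C8=O, which is a vinylogous amide. On heating, adduct 10 opens its C7–C8 bond by conrotatory 4π ring opening with the hydroxyl turning outward, so the aryl group lies cis to the ketene, and the ketene carbon then bonds to an ortho carbon of the arene. This is the only ring closed, a six-membered carbocycle formed by thermal 6π electrocyclisation; tautomerisation gives hydroquinone 11 and air oxidises it to the quinone. The closest known reaction type is the Moore ring expansion of 4-aryl-4-hydroxycyclobutenones made from squarate esters. No stereocentre results, because the carbinol carbon of 10 becomes a carbonyl carbon. Two selectivities are needed: carbonyl choice in the addition, secured by the donor difference between nitrogen and sulfur, and ortho choice in the closure, secured by bromine crowding the position between it and the ipso carbon; together they place the N-side carbonyl para to chlorine and the S-side carbonyl para to bromine.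

Step 4
Reactants: 12 7-bromo-8-chloro-4-(4-methoxybenzyl)-3,4-dihydro-2H-naphtho[2,3-b][1,4]thiazine-5,10-dione
Product: 13 7-bromo-8-chloro-4-(4-methoxybenzyl)-3,4-dihydro-2H-naphtho[2,3-b][1,4]thiazine-5,10-dione 1,1-dioxide
Conditions: mCPBA (3 equiv), NaHCO3, CH2Cl2, 0 °C → rt
Reagents that add atoms: 3-chloroperoxybenzoic acid (mCPBA), O=C(OO)c1cccc(Cl)c1
Why: In 12 the nitrogen is a vinylogous amide and the quinone double bond is electron-poor, so the peracid oxidises only sulfur, first to the sulfoxide and then to the sulfone (sulfide-to-sulfone oxidation).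

Step 5
Reactants: 13 quinone sulfone
Product: 15 7-bromo-8-chloro-5,10-dimethoxy-4-(4-methoxybenzyl)-3,4-dihydro-2H-naphtho[2,3-b][1,4]thiazine 1,1-dioxide, via sulfonyl hydroquinone 14 (not isolated)
Conditions: Na2S2O4, Bu4NBr (cat.), THF/H2O, rt, Ar; then aq. KOH, Me2SO4, rt
Reagents that add atoms: dimethyl sulfate, COS(=O)(=O)OC
Why: Reductive methylation: dithionite reduces the quinone and the hydroquinone dianion is O-methylated under phase transfer, which masks the quinone against enolates, Pd(0) and base in steps 6 to 9 while the tertiary N-PMB nitrogen and the sulfone stay untouched.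

Step 6
Reactants: 15 dimethoxy aryl bromide; 16 2,6-dimethylcyclohexanone (commercial cis/trans mixture)
Product: 17 (2S)-2-[8-chloro-5,10-dimethoxy-4-(4-methoxybenzyl)-1,1-dioxo-3,4-dihydro-2H-naphtho[2,3-b][1,4]thiazin-7-yl]-2,6-dimethylcyclohexan-1-one (both C6 epimers)
Conditions: Pd2(dba)3 (5 mol %), BINAP (12 mol %, the antipode that gives 2S), NaOtBu (1.5 equiv), 16 (2.5 equiv), toluene, 80–100 °C
Reagents that add atoms: none
Why: Pd-catalysed asymmetric α-arylation of a ketone enolate: oxidative addition takes place at C–Br and not at C–Cl, the only enolate that 16 can form is tetrasubstituted so that reductive elimination must create the aryl-bearing quaternary carbon, and its S configuration is set by the chiral bisphosphine on palladium (catalyst control), while C6 remains a mixture that step 7 erases.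

Step 7
Reactants: 17 α-aryl ketone
Product: 19 (6S)-6-[8-chloro-5,10-dimethoxy-4-(4-methoxybenzyl)-1,1-dioxo-3,4-dihydro-2H-naphtho[2,3-b][1,4]thiazin-7-yl]-2,6-dimethylcyclohex-1-en-1-yl trifluoromethanesulfonate, via potassium enolate 18 (not isolated)
Conditions: KHMDS (1.2 equiv), THF, −78 → 0 °C; PhNTf2, 0 °C → rt
Reagents that add atoms: N-phenylbis(trifluoromethanesulfonimide), O=S(=O)(N(c1ccccc1)S(=O)(=O)C(F)(F)F)C(F)(F)F
Why: Only C6 of 17 carries an α-hydrogen, the ketone enolate is favoured over the α-sulfonyl carbanion once proton transfer has equilibrated at 0 °C, and O-sulfonylation with PhNTf2 converts both C6 epimers into one enol triflate without touching the quaternary carbon.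

Step 8
Reactants: 19 enol triflate
Product: 20 (6R)-6-[8-chloro-5,10-dimethoxy-4-(4-methoxybenzyl)-1,1-dioxo-3,4-dihydro-2H-naphtho[2,3-b][1,4]thiazin-7-yl]-2,6-dimethylcyclohex-1-ene-1-carbaldehyde
Conditions: Pd(PPh3)4 (5 mol %), LiCl, CO (3 atm), Bu3SnH (slow addition), THF, 60 °C
Reagents that add atoms: carbon monoxide, [C-]#[O+]
Why: Pd-catalysed reductive carbonylation (formylation) of an enol triflate: oxidative addition, CO insertion and capture of the acyl-palladium by tin hydride give the enal, while the aryl chloride does not react with Pd(PPh3)4 at this temperature (the descriptor becomes R only because chlorine now outranks the formyl-bearing carbon in the CIP order; the spatial arrangement is unchanged).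

Step 9
Reactants: 20 enal aryl chloride
Product: 21 7-[(1S)-2-formyl-1,3-dimethylcyclohex-2-en-1-yl]-5,10-dimethoxy-4-(4-methoxybenzyl)-1,1-dioxo-3,4-dihydro-2H-naphtho[2,3-b][1,4]thiazine-8-carboxylic acid
Conditions: Pd(OAc)2 (5 mol %), dcpp·2HBF4 (10 mol %), K2CO3, H2O (5 equiv), CO (1 atm), DMSO, 110 °C; then aq. citric acid
Reagents that add atoms: carbon monoxide, [C-]#[O+]; water, O
Why: Pd-catalysed hydroxycarbonylation of an aryl chloride with an electron-rich chelating bis(dicyclohexylphosphine): insertion into C–Cl, CO insertion and attack of water give the carboxylate, and any dienol lactone formed by intramolecular capture of the acyl-palladium is saponified again under the aqueous carbonate conditions.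

Step 10
Reactants: 21 dimethoxy aldehydo acid
Product: 22 7-[(1S)-2-formyl-1,3-dimethylcyclohex-2-en-1-yl]-1,1,5,10-tetraoxo-3,4,5,10-tetrahydro-2H-naphtho[2,3-b][1,4]thiazine-8-carboxylic acid
Conditions: CAN (5 equiv), MeCN/H2O (3:1), 0 °C → rt
Reagents that add atoms: water, O
Why: Ceric ammonium nitrate oxidises the amino-dimethoxynaphthalene to the quinone (oxidative demethylation, oxygen from water) and removes the p-methoxybenzyl group by benzylic oxidation and hydrolysis, whereas the electron-poor enal, the acid and the sulfone are inert to Ce(IV), which is why the oxidation is placed before the electron-rich dienol lactone exists.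

Step 11
Reactants: 22 quinone aldehydo acid
Product: 24 target CNP0348176.1 (S), via acid chloride 23 (not isolated)
Conditions: (COCl)2 (1.2 equiv), DMF (cat.), CH2Cl2, 0 °C; then Et3N (3 equiv), DMAP (cat.), 0 °C → rt
Reagents that add atoms: none
Why: Enol lactonisation of an aldehydo acid: the acid chloride acylates the oxygen of the neighbouring enal within a seven-membered ring and amine-mediated loss of HCl removes a proton from the ring CH2 next to the methyl-bearing carbon, which gives the more substituted endocyclic diene conjugated with the new enol ester and leaves the quaternary stereocentre untouched.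

**Compound list**
1 | cysteamine (2-aminoethanethiol) | NCCS | starting material
2 | 4-methoxybenzaldehyde | COc1ccc(C=O)cc1 | starting material
3 | 2-(4-methoxyphenyl)thiazolidine | COc1ccc(C2NCCS2)cc1 | intermediate
4 | 2-[(4-methoxybenzyl)amino]ethanethiol | COc1ccc(CNCCS)cc1 | intermediate
5 | diethyl squarate | CCOC1=C(OCC)C(=O)C1=O | starting material
6 | 3-ethoxy-4-[(4-methoxybenzyl)(2-sulfanylethyl)amino]cyclobut-3-ene-1,2-dione | CCOC1=C(N(CCS)Cc2ccc(OC)cc2)C(=O)C1=O | intermediate
7 | 5-(4-methoxybenzyl)-2-thia-5-azabicyclo[4.2.0]oct-1(6)-ene-7,8-dione | O=C1C(=O)C2=C1N(Cc1ccc(OC)cc1)CCS2 | intermediate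
8 | 2-bromo-1-chloro-4-iodobenzene | Clc1ccc(I)cc1Br | starting material
9 | 3-bromo-4-chlorophenyllithium | [Li]c1ccc(Cl)c(Br)c1 | intermediate
10 | 7-(3-bromo-4-chlorophenyl)-7-hydroxy-5-(4-methoxybenzyl)-2-thia-5-azabicyclo[4.2.0]oct-1(6)-en-8-one (racemic carbinol) | O=C1C2=C(N(Cc3ccc(OC)cc3)CCS2)C1(O)c1ccc(Cl)c(Br)c1 | intermediate
11 | 7-bromo-8-chloro-4-(4-methoxybenzyl)-3,4-dihydro-2H-naphtho[2,3-b][1,4]thiazine-5,10-diol | Oc1c2N(Cc3ccc(OC)cc3)CCSc2c(O)c2cc(Cl)c(Br)cc12 | intermediate
12 | 7-bromo-8-chloro-4-(4-methoxybenzyl)-3,4-dihydro-2H-naphtho[2,3-b][1,4]thiazine-5,10-dione | O=C1C2=C(SCCN2Cc2ccc(OC)cc2)C(=O)c2cc(Cl)c(Br)cc12 | intermediate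
13 | 7-bromo-8-chloro-4-(4-methoxybenzyl)-3,4-dihydro-2H-naphtho[2,3-b][1,4]thiazine-5,10-dione 1,1-dioxide | O=C1C2=C(C(=O)c3cc(Cl)c(Br)cc13)S(=O)(=O)CCN2Cc1ccc(OC)cc1 | intermediate
14 | 7-bromo-8-chloro-5,10-dihydroxy-4-(4-methoxybenzyl)-3,4-dihydro-2H-naphtho[2,3-b][1,4]thiazine 1,1-dioxide | Oc1c2N(Cc3ccc(OC)cc3)CCS(=O)(=O)c2c(O)c2cc(Cl)c(Br)cc12 | intermediate
15 | 7-bromo-8-chloro-5,10-dimethoxy-4-(4-methoxybenzyl)-3,4-dihydro-2H-naphtho[2,3-b][1,4]thiazine 1,1-dioxide | COc1c2N(Cc3ccc(OC)cc3)CCS(=O)(=O)c2c(OC)c2cc(Cl)c(Br)cc12 | intermediate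
16 | 2,6-dimethylcyclohexanone (cis/trans mixture) | CC1CCCC(C)C1=O | starting material
17 | (2S)-2-[8-chloro-5,10-dimethoxy-4-(4-methoxybenzyl)-1,1-dioxo-3,4-dihydro-2H-naphtho[2,3-b][1,4]thiazin-7-yl]-2,6-dimethylcyclohexan-1-one (C6 epimers) | CC1CCC[C@](c2cc3c(OC)c4N(Cc5ccc(OC)cc5)CCS(=O)(=O)c4c(OC)c3cc2Cl)(C)C1=O | intermediate
18 | potassium (6S)-6-[8-chloro-5,10-dimethoxy-4-(4-methoxybenzyl)-1,1-dioxo-3,4-dihydro-2H-naphtho[2,3-b][1,4]thiazin-7-yl]-2,6-dimethylcyclohex-1-en-1-olate | [K+].CC1=C([O-])[C@](C)(c2cc3c(OC)c4N(Cc5ccc(OC)cc5)CCS(=O)(=O)c4c(OC)c3cc2Cl)CCC1 | intermediate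
19 | (6S)-6-[8-chloro-5,10-dimethoxy-4-(4-methoxybenzyl)-1,1-dioxo-3,4-dihydro-2H-naphtho[2,3-b][1,4]thiazin-7-yl]-2,6-dimethylcyclohex-1-en-1-yl trifluoromethanesulfonate | CC1=C(OS(=O)(=O)C(F)(F)F)[C@](C)(c2cc3c(OC)c4N(Cc5ccc(OC)cc5)CCS(=O)(=O)c4c(OC)c3cc2Cl)CCC1 | intermediate
20 | (6R)-6-[8-chloro-5,10-dimethoxy-4-(4-methoxybenzyl)-1,1-dioxo-3,4-dihydro-2H-naphtho[2,3-b][1,4]thiazin-7-yl]-2,6-dimethylcyclohex-1-ene-1-carbaldehyde (same spatial arrangement as 19; descriptor changed by CIP ranking) | CC1=C(C=O)[C@](C)(c2cc3c(OC)c4N(Cc5ccc(OC)cc5)CCS(=O)(=O)c4c(OC)c3cc2Cl)CCC1 | intermediate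
21 | 7-[(1S)-2-formyl-1,3-dimethylcyclohex-2-en-1-yl]-5,10-dimethoxy-4-(4-methoxybenzyl)-1,1-dioxo-3,4-dihydro-2H-naphtho[2,3-b][1,4]thiazine-8-carboxylic acid | CC1=C(C=O)[C@](C)(c2cc3c(OC)c4N(Cc5ccc(OC)cc5)CCS(=O)(=O)c4c(OC)c3cc2C(=O)O)CCC1 | intermediate
22 | 7-[(1S)-2-formyl-1,3-dimethylcyclohex-2-en-1-yl]-1,1,5,10-tetraoxo-3,4,5,10-tetrahydro-2H-naphtho[2,3-b][1,4]thiazine-8-carboxylic acid | CC1=C(C=O)[C@](C)(c2cc3c(cc2C(=O)O)C(=O)C2=C(C3=O)NCCS2(=O)=O)CCC1 | intermediate
23 | 7-[(1S)-2-formyl-1,3-dimethylcyclohex-2-en-1-yl]-1,1,5,10-tetraoxo-3,4,5,10-tetrahydro-2H-naphtho[2,3-b][1,4]thiazine-8-carbonyl chloride | CC1=C(C=O)[C@](C)(c2cc3c(cc2C(=O)Cl)C(=O)C2=C(C3=O)NCCS2(=O)=O)CCC1 | intermediate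
24 | CNP0348176.1: (S)-dienol lactone in which the seven-membered ring C8–C(=O)–O–CH=C–C(quaternary, CH3)–C7 is fused to the 1,1-dioxo-3,4-dihydro-2H-naphtho[2,3-b][1,4]thiazine-5,10-dione and to a cyclohexene bearing the second methyl on its ring C=CH | CC1=CCC[C@]2(C)C1=COC(=O)c1cc3c(cc12)C(=O)C1=C(C3=O)S(=O)(=O)CCN1 | target

**Step count and risks**
Total steps: 11. Longest linear sequence: 11 steps (1 → 24); compounds 2, 5, 8 and 16 enter as single commercial reagents.

Steps most likely to fail:

1. Step 6. The palladium enolate of a fully substituted enolate carbon may couple slowly with the ortho-chlorinated aryl bromide. The chiral bisphosphine may also discriminate the enolate faces poorly, because the enolate is racemic at C6 and equilibrates only through the ketone. Either process would give the quaternary carbon in low enantiomeric purity or not at all. Fallback: the stereocentre is obtained by resolution instead of catalyst control. Setting out from 15 and 16, an achiral and more active catalyst (Pd(dba)2, 1,1'-bis(di-tert-butylphosphino)ferrocene, NaOtBu, toluene, 70 °C) should give the racemic ketone F1 as all four stereoisomers. KHMDS and PhNTf2 as in step 7 lead through the racemic potassium enolate F2 to the racemic enol triflate F3, which has a single stereocentre and is resolved by preparative SFC on a chiral stationary phase. The S enantiomer is compound 19, where the route is rejoined before step 8.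

2. Step 3. The aryllithium may add to the other carbonyl of 7 (C8, next to the sulfur-bearing carbon) or to both. The ring expansion would then place bromine and chlorine the wrong way round relative to nitrogen and sulfur. Fallback: dione 7 is kept, but the halogen positions in the aryl partner are exchanged so that addition at C8 becomes the productive event. The isomeric iodide 1-bromo-2-chloro-4-iodobenzene F4 is converted with n-BuLi (THF, −78 °C) into 4-bromo-3-chlorophenyllithium F5, whose addition at C8 gives the isomeric adduct 8-(4-bromo-3-chlorophenyl)-8-hydroxy-5-(4-methoxybenzyl)-2-thia-5-azabicyclo[4.2.0]oct-1(6)-en-7-one F6. On thermolysis in p-xylene the carbinol carbon ends next to sulfur and the ketene carbon next to nitrogen, with closure at the ortho carbon remote from chlorine. This leads through the same hydroquinone 11 and, after air oxidation, returns to the route at 12. If either iodide gives a mixture of adducts, these are separated at the hydroxycyclobutenone stage before heating.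

3. Step 9. Palladium saturated with CO may fail to insert into the C–Cl bond that lies ortho to the quaternary carbon, and the enal may degrade in hot aqueous carbonate before carbonylation occurs. Fallback: the oxidative addition is run without CO and the carboxyl carbon is taken from CO2. Setting out from 20, Miyaura borylation (Pd2(dba)3, XPhos, B2pin2, KOAc, dioxane, 100 °C) should give the aryl pinacolboronate (6S)-6-[5,10-dimethoxy-4-(4-methoxybenzyl)-1,1-dioxo-8-(4,4,5,5-tetramethyl-1,3,2-dioxaborolan-2-yl)-3,4-dihydro-2H-naphtho[2,3-b][1,4]thiazin-7-yl]-2,6-dimethylcyclohex-1-ene-1-carbaldehyde F7. Copper-catalysed carboxylation of the boronate (CuI, a bisoxazoline ligand, CsF, CO2 1 atm, DMF, 90 °C; acidic work-up) then gives acid 21, where the route is rejoined before step 10.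

Further compounds
F1 | step 6 | 2-[8-chloro-5,10-dimethoxy-4-(4-methoxybenzyl)-1,1-dioxo-3,4-dihydro-2H-naphtho[2,3-b][1,4]thiazin-7-yl]-2,6-dimethylcyclohexan-1-one (racemic, all stereoisomers) | CC1CCCC(c2cc3c(OC)c4N(Cc5ccc(OC)cc5)CCS(=O)(=O)c4c(OC)c3cc2Cl)(C)C1=O
F2 | step 6 | racemic potassium 6-[8-chloro-5,10-dimethoxy-4-(4-methoxybenzyl)-1,1-dioxo-3,4-dihydro-2H-naphtho[2,3-b][1,4]thiazin-7-yl]-2,6-dimethylcyclohex-1-en-1-olate | [K+].CC1=C([O-])C(C)(c2cc3c(OC)c4N(Cc5ccc(OC)cc5)CCS(=O)(=O)c4c(OC)c3cc2Cl)CCC1
F3 | step 6 | racemic 6-[8-chloro-5,10-dimethoxy-4-(4-methoxybenzyl)-1,1-dioxo-3,4-dihydro-2H-naphtho[2,3-b][1,4]thiazin-7-yl]-2,6-dimethylcyclohex-1-en-1-yl trifluoromethanesulfonate | CC1=C(OS(=O)(=O)C(F)(F)F)C(C)(c2cc3c(OC)c4N(Cc5ccc(OC)cc5)CCS(=O)(=O)c4c(OC)c3cc2Cl)CCC1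
F4 | step 3 | 1-bromo-2-chloro-4-iodobenzene | Brc1ccc(I)cc1Cl
F5 | step 3 | 4-bromo-3-chlorophenyllithium | [Li]c1ccc(Br)c(Cl)c1
F6 | step 3 | 8-(4-bromo-3-chlorophenyl)-8-hydroxy-5-(4-methoxybenzyl)-2-thia-5-azabicyclo[4.2.0]oct-1(6)-en-7-one (racemic carbinol) | O=C1C2=C(SCCN2Cc2ccc(OC)cc2)C1(O)c1ccc(Br)c(Cl)c1
F7 | step 9 | (6S)-6-[5,10-dimethoxy-4-(4-methoxybenzyl)-1,1-dioxo-8-(4,4,5,5-tetramethyl-1,3,2-dioxaborolan-2-yl)-3,4-dihydro-2H-naphtho[2,3-b][1,4]thiazin-7-yl]-2,6-dimethylcyclohex-1-ene-1-carbaldehyde | CC1=C(C=O)[C@](C)(c2cc3c(OC)c4N(Cc5ccc(OC)cc5)CCS(=O)(=O)c4c(OC)c3cc2B2OC(C)(C)C(C)(C)O2)CCC1
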